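**Retrosynthetic overview**
1. The dihydropyran ring is cut last by a retro oxa-Diels–Alder (O–C4 and C1′–C5 bonds), giving (−)-β-caryophyllene and an isobutyryl-substituted alkylidene trione.
2. The alkylidene trione is cut at its exocyclic C=C (Knoevenagel) into syncarpic acid and 3-methyl-2-oxobutanal; it is made in the flask.
3. Syncarpic acid comes from 2′,4′,6′-trihydroxyacetophenone by dearomatising tetra-C-methylation, then retro-Claisen deacetylation.
4. 3-Methyl-2-oxobutanal comes from 3-methylbutan-2-one by Riley oxidation.
5. Ring order: the trione ring first (from the arene); the cyclobutane and nine-membered ring are bought with caryophyllene; the dihydropyran ring is formed last.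

Assumption: natural (−)-β-caryophyllene (1R,9S,4E) is bought as the single enantiomer. Caryophyllane numbering (C1–C15) is used, and the pyran carbon bearing the isobutyryl group is called C1′.

**Step 1**
Reactants: 1 1-(2,4,6-trihydroxyphenyl)ethan-1-one; 2 iodomethane
Product: 3 acetylsyncarpic acid (2-acetyl-3-hydroxy-4,4,6,6-tetramethylcyclohex-2-ene-1,5-dione)
Conditions: NaOMe (6 equiv), MeI (6 equiv), MeOH, 0 °C to reflux; then aq HCl
Reagents that add atoms: iodomethane, CI
Why: Dearomatising exhaustive C-alkylation of the phloroglucinol polyanion, in which the acetyl group blocks the third ring carbon so that only the two free ring CH positions are gem-dimethylated; no stereocenter is formed.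

**Step 2**
Reactants: 3 acetylsyncarpic acid
Product: 4 syncarpic acid (2,2,4,4-tetramethylcyclohexane-1,3,5-trione)
Conditions: 6 M aq HCl, reflux
Reagents that add atoms: none
Why: Acid-mediated retro-Claisen deacylation removes the exocyclic acetyl group as acetic acid because the ring carbonyls are shielded by the flanking quaternary carbons; no stereocenter is formed.

**Step 3**
Reactants: 5 3-methylbutan-2-one
Product: 6 3-methyl-2-oxobutanal (isopropylglyoxal)
Conditions: SeO2 (1.0 equiv), 1,4-dioxane/H2O, reflux; filter, distil, use fresh
Reagents that add atoms: selenium dioxide, O=[Se]=O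
Why: Riley oxidation of a methyl ketone to the glyoxal, where only the methyl side can be taken to a carbonyl; no stereocenter is formed.

**Step 4**
Reactants: 4 syncarpic acid; 6 3-methyl-2-oxobutanal; 7 (−)-β-caryophyllene
Product: 9 target, via alkylidene trione 8 (not isolated)
Conditions: 7 (3 equiv), 6 (1.2 equiv), ethylenediammonium diacetate (10 mol %), 4 Å MS, toluene, rt to 60 °C; 4 added slowly in THF; chromatography
Reagents that add atoms: none
Why: Domino Knoevenagel/inverse-electron-demand oxa-Diels–Alder reaction in which the aldehyde carbon of 6 condenses with 4 to give oxadiene 8, which adds suprafacially to the strained (E)-C4=C5 bond of 7 on its exposed face (the face epoxidised in natural caryophyllene oxide) with oxygen going to the tertiary C4, fixing 4R,5S; the orientation with the isobutyryl group outside on the oxadiene and the C4-methyl/C6 edge of the alkene beneath it gives 1′R (H-1′ cis to H-5), and C1 and C9 are carried over unchanged from 7.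

**Compound list**
1 | 1-(2,4,6-trihydroxyphenyl)ethan-1-one (2′,4′,6′-trihydroxyacetophenone) | CC(=O)c1c(O)cc(O)cc1O | starting material
2 | iodomethane | CI | starting material
3 | acetylsyncarpic acid (2-acetyl-3-hydroxy-4,4,6,6-tetramethylcyclohex-2-ene-1,5-dione) | CC(=O)C1=C(O)C(C)(C)C(=O)C(C)(C)C1=O | intermediate
4 | syncarpic acid (2,2,4,4-tetramethylcyclohexane-1,3,5-trione, drawn as the triketone) | CC1(C)C(=O)CC(=O)C(C)(C)C1=O | intermediate
5 | 3-methylbutan-2-one | CC(C)C(C)=O | starting material
6 | 3-methyl-2-oxobutanal (isopropylglyoxal) | CC(C)C(=O)C=O | intermediate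
7 | (−)-β-caryophyllene (1R,9S,4E) | C=C1CC/C=C(\C)CC[C@@H]2[C@@H]1CC2(C)C | starting material
8 | alkylidene trione (2,2,4,4-tetramethyl-6-(3-methyl-2-oxobutylidene)cyclohexane-1,3,5-trione) | CC(C)C(=O)C=C1C(=O)C(C)(C)C(=O)C(C)(C)C1=O | intermediate
9 | target (1R,4R,5S,9S,1′R; dihydropyran trans-fused at C4–C5, O on C4, isobutyryl on C1′ with H-1′ cis to H-5, C8 exocyclic methylene, trans-fused cyclobutane) | C=C1CC[C@H]2[C@@H](C(=O)C(C)C)C3=C(O[C@]2(C)CC[C@@H]2[C@@H]1CC2(C)C)C(C)(C)C(=O)C(C)(C)C3=O | target

**Totals**
Total step count: 4. Longest linear sequence: 3 (steps 1, 2, 4); step 3 is a one-step side branch.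

**Steps most likely to fail**

Step 4 is the most likely to fail. Free 4 can add to 8 to give a 2:1 adduct, 8 can oligomerise, and the endo/exo ratio at C1′ cannot be predicted with confidence. The fallback sets out from 4 and 6, which are condensed reductively (Hantzsch ester, L-proline cat., CH2Cl2, rt) to 2,2,4,4-tetramethyl-6-(3-methyl-2-oxobutyl)cyclohexane-1,3,5-trione F1, a stable saturated precursor. F1 is then dehydrogenated with TEMPO and Ag2O (THF, rt) in the presence of 7 (3 equiv), so that the oxadiene is released slowly with no free 4 in the flask; this comes back to the route at 8 and hence at 9. If the adduct mixture is dominated by the C1′ epimer F2, it is equilibrated through the enolate of its isobutyryl ketone (DBU, toluene, 60 °C) and re-chromatographed to give more 9.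

Step 3 is the second risk. The tertiary C–H may be oxidised in competition, the glyoxal may over-oxidise, and it is volatile and hydrate-forming. The fallback sets out from 5, which is brominated on the methyl side (Br2, MeOH, 0–10 °C) to 1-bromo-3-methylbutan-2-one F3; a Kornblum oxidation (DMSO, NaHCO3, rt to 60 °C) then comes back to the route at 6.

Step 1 is the third risk, through incomplete C-methylation or O-methylation. The fallback sets out from 2, which is used to alkylate commercial methyl 2,4,6-trihydroxybenzoate (NaOMe, MeOH, reflux) to methyl 2-hydroxy-3,3,5,5-tetramethyl-4,6-dioxocyclohex-1-ene-1-carboxylate F4. The ester blocking group is then removed by hydrolysis and decarboxylation (6 M aq HCl, reflux) instead of by retro-Claisen cleavage, which comes back to the route at 4 and bypasses 3.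

**Further compounds**
F1 | step 4 | 2,2,4,4-tetramethyl-6-(3-methyl-2-oxobutyl)cyclohexane-1,3,5-trione | CC(C)C(=O)CC1C(=O)C(C)(C)C(=O)C(C)(C)C1=O
F2 | step 4 | C1′ epimer of the target (1R,4R,5S,9S,1′S) | C=C1CC[C@H]2[C@H](C(=O)C(C)C)C3=C(O[C@]2(C)CC[C@@H]2[C@@H]1CC2(C)C)C(C)(C)C(=O)C(C)(C)C3=O
F3 | step 3 | 1-bromo-3-methylbutan-2-one | CC(C)C(=O)CBr
F4 | step 1 | methyl 2-hydroxy-3,3,5,5-tetramethyl-4,6-dioxocyclohex-1-ene-1-carboxylate | COC(=O)C1=C(O)C(C)(C)C(=O)C(C)(C)C1=O
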